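**Plan**

1. Retrosynthesis: the three phenols are masked as MOM ethers, ring C is opened at O1–C8a (aryl C–O bond), the C2 carbinol is traced back to a ketone, and C3–C4 is cut (as the C=C of a chalcone) into a ring B methyl ketone and a ring A aldehyde.
2. The C6 1,1-dimethylallyl group and the C2′/C3′ prenyl groups are cut at their aryl–C bonds to aryl halides and one reagent, prenylB(pin), coupled in the γ mode on ring A and in the α mode on ring B.
3. Forward: ring A aldehyde 7 (4 steps) and ring B ketone 15 (6 steps) are joined by Claisen–Schmidt condensation; conjugate reduction and asymmetric ketone reduction give the open-chain alcohol, ring C closes last, and MOM removal ends the route.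
4. Enabling feature: O1 of ring C is bonded both to aromatic C8a of ring A and to the stereogenic C2, so ring C can be closed at O1–C8a with every bond at C2 left intact.
5. Stereochemistry: the single stereocentre C2 (S) comes from Noyori–Ikariya transfer hydrogenation of ketone 18 with the (S,S)-TsDPEN ruthenium catalyst and is retained in the cyclisation.

Key step: step 14

Remark: flavan numbering is used (O1, C2, C3, C4, C4a, C5–C8, C8a; primes for ring B; ring A = benzo ring, ring B = C2 aryl group, ring C = pyran); compounds 1, 4 and 8 are taken as catalogue chemicals.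

**Route**

Step 1
Reactants: 1 2-bromo-4-hydroxybenzonitrile
Product: 2 2-bromo-4-hydroxy-5-iodobenzonitrile
Conditions: NIS (1.05 equiv), p-TsOH·H2O (10 mol %), MeCN, 0 °C to rt
Reagents that add atoms: N-iodosuccinimide, O=C1CCC(=O)N1I
Why: Electrophilic aromatic iodination of a phenol goes ortho to OH, and of the two ortho sites the one wedged between OH and Br is shielded, so iodine should enter C5.

Step 2
Reactants: 2 2-bromo-4-hydroxy-5-iodobenzonitrile
Product: 3 2-bromo-5-iodo-4-(methoxymethoxy)benzonitrile
Conditions: MOMCl (1.5 equiv), i-Pr2NEt, CH2Cl2, 0 °C to rt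
Reagents that add atoms: chloromethyl methyl ether, COCCl
Why: Williamson-type O-alkylation of the acidic phenol with an α-chloro ether should give the MOM acetal, which is stable to the basic, organometallic and palladium conditions that follow.

Step 3
Reactants: 3 2-bromo-5-iodo-4-(methoxymethoxy)benzonitrile; 4 4,4,5,5-tetramethyl-2-(3-methylbut-2-en-1-yl)-1,3,2-dioxaborolane (prenylB(pin))
Product: 5 2-bromo-4-(methoxymethoxy)-5-(2-methylbut-3-en-2-yl)benzonitrile
Conditions: 4 (1.2 equiv), Pd(OAc)2 (3 mol %), 2-{bis[3,5-bis(trifluoromethyl)phenyl]phosphino}-3,6-dimethoxy-2′,4′,6′-triisopropylbiphenyl (6 mol %), aq. K3PO4, MeCN, 70 °C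
Reagents that add atoms: none
Why: This is a Suzuki–Miyaura allyl–aryl coupling run in its γ-selective mode: oxidative addition at C–I outpaces C–Br, SE2′ transmetalation places palladium on the tertiary allyl carbon, and the electron-poor diarylphosphine should speed C–C reductive elimination ahead of σ–π–σ isomerisation, giving the 1,1-dimethylallyl group.

Step 4
Reactants: 5 2-bromo-4-(methoxymethoxy)-5-(2-methylbut-3-en-2-yl)benzonitrile
Product: 7 2-bromo-4-(methoxymethoxy)-5-(2-methylbut-3-en-2-yl)benzaldehyde, via N-diisobutylaluminio aldimine 6 (not isolated)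
Conditions: i-Bu2AlH (1.2 equiv), toluene, −78 °C; then aq. citric acid, 0 °C
Reagents that add atoms: water, O
Why: Partial nitrile reduction with i-Bu2AlH stops at the aluminium aldimine, whose mild hydrolysis should give the aldehyde without touching the aryl bromide, the MOM ether or the alkene.

Step 5
Reactants: 8 3-bromo-4-hydroxy-5-methoxybenzaldehyde (5-bromovanillin)
Product: 9 2,3-dibromo-4-hydroxy-5-methoxybenzaldehyde
Conditions: Br2 (1.1 equiv), Fe powder (cat.), AcOH, rt
Reagents that add atoms: bromine, BrBr
Why: In this electrophilic aromatic bromination both sites ortho to OH are filled, so the methoxy group should steer the second bromine to its para position, next to the first bromine.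

Step 6
Reactants: 9 2,3-dibromo-4-hydroxy-5-methoxybenzaldehyde
Product: 10 2,3-dibromo-4,5-dihydroxybenzaldehyde
Conditions: AlCl3 (1.3 equiv), pyridine (4.5 equiv), CH2Cl2, reflux; then aq. HCl
Reagents that add atoms: none
Why: Lewis-acid-assisted O-demethylation: AlCl3 chelates the phenoxide and the neighbouring methoxy oxygen and pyridine removes the methyl group by SN2, a cleavage specific to a methoxy group ortho to a free phenol.

Step 7
Reactants: 10 2,3-dibromo-4,5-dihydroxybenzaldehyde
Product: 11 2,3-dibromo-4,5-bis(methoxymethoxy)benzaldehyde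
Conditions: MOMCl (3 equiv), i-Pr2NEt (4 equiv), CH2Cl2, 0 °C to rt
Reagents that add atoms: chloromethyl methyl ether, COCCl
Why: Double Williamson-type O-alkylation should protect the air-sensitive catechol as its bis-MOM ether in the same form as the ring A phenol.

Step 8
Reactants: 11 2,3-dibromo-4,5-bis(methoxymethoxy)benzaldehyde
Product: 12 rac-1-[2,3-dibromo-4,5-bis(methoxymethoxy)phenyl]ethan-1-ol
Conditions: MeMgBr (1.2 equiv), THF, −78 to 0 °C; aq. NH4Cl
Reagents that add atoms: methylmagnesium bromide, C[Mg]Br
Why: Grignard addition to the aldehyde is much faster than bromine–magnesium exchange at low temperature, and the racemic carbinol centre is removed in the next step.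

Step 9
Reactants: 12 rac-1-[2,3-dibromo-4,5-bis(methoxymethoxy)phenyl]ethan-1-ol
Product: 13 1-[2,3-dibromo-4,5-bis(methoxymethoxy)phenyl]ethan-1-one
Conditions: Dess–Martin periodinane (1.3 equiv), CH2Cl2, rt
Reagents that add atoms: none
Why: Dess–Martin oxidation of the secondary benzylic alcohol should give the methyl ketone under near-neutral conditions that leave the MOM ethers alone, and it removes the free alcohol before the palladium step.

Step 10
Reactants: 13 1-[2,3-dibromo-4,5-bis(methoxymethoxy)phenyl]ethan-1-one; 4 prenylB(pin)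
Product: 15 1-[4,5-bis(methoxymethoxy)-2,3-bis(3-methylbut-2-en-1-yl)phenyl]ethan-1-one, via monoprenylated bromo ketone 14 (not isolated)
Conditions: 4 (3 equiv), PdCl2(IPent)(3-chloropyridine) (4 mol %; IPent = 1,3-bis[2,6-di(pentan-3-yl)phenyl]imidazol-2-ylidene), aq. KOH (5 M), THF, 70 °C
Reagents that add atoms: none
Why: This is a Suzuki–Miyaura allyl–aryl coupling in its α-selective mode: the very bulky N-heterocyclic carbene makes the tertiary σ-allyl palladium relax to the primary one before reductive elimination and tolerates flanked aryl bromides, so both bromides should be replaced by linear prenyl groups whichever reacts first.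

Step 11
Reactants: 15 1-[4,5-bis(methoxymethoxy)-2,3-bis(3-methylbut-2-en-1-yl)phenyl]ethan-1-one; 7 2-bromo-4-(methoxymethoxy)-5-(2-methylbut-3-en-2-yl)benzaldehyde
Product: 17 (E)-3-[2-bromo-4-(methoxymethoxy)-5-(2-methylbut-3-en-2-yl)phenyl]-1-[4,5-bis(methoxymethoxy)-2,3-bis(3-methylbut-2-en-1-yl)phenyl]prop-2-en-1-one, via racemic aldol adduct 16 (not isolated)
Conditions: KOH, EtOH/THF, rt
Reagents that add atoms: none
Why: In this Claisen–Schmidt condensation the methyl ketone enolate adds to the non-enolisable aldehyde and E1cB loss of water should give the (E)-chalcone, forming the C3–C4 bond.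

Step 12
Reactants: 17 the (E)-chalcone
Product: 18 3-[2-bromo-4-(methoxymethoxy)-5-(2-methylbut-3-en-2-yl)phenyl]-1-[4,5-bis(methoxymethoxy)-2,3-bis(3-methylbut-2-en-1-yl)phenyl]propan-1-one
Conditions: [(Ph3P)CuH]6 (0.35 equiv), H2O (2 equiv), degassed THF, rt
Reagents that add atoms: none
Why: Stryker conjugate reduction delivers hydride from copper to the β-carbon of the enone only, so the isolated vinyl and prenyl alkenes, the aryl bromide and the carbonyl group should survive.

Step 13
Reactants: 18 the saturated ketone
Product: 19 (S)-1-[4,5-bis(methoxymethoxy)-2,3-bis(3-methylbut-2-en-1-yl)phenyl]-3-[2-bromo-4-(methoxymethoxy)-5-(2-methylbut-3-en-2-yl)phenyl]propan-1-ol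
Conditions: RuCl(p-cymene)[(S,S)-TsDPEN] (2 mol %), HCO2H/Et3N (5:2), DMF, 40 °C
Reagents that add atoms: none
Why: In this Noyori–Ikariya asymmetric transfer hydrogenation the (S,S)-TsDPEN ruthenium hydride, guided by the CH–π contact between its η6-arene and the ketone aryl ring, should deliver hydride to the Re face of the aryl alkyl ketone and set C2 as (S), while isolated alkenes and the aryl bromide are not reduced.

Step 14
Reactants: 19 the (S)-bromo alcohol
Product: 20 (S)-2-[4,5-bis(methoxymethoxy)-2,3-bis(3-methylbut-2-en-1-yl)phenyl]-7-(methoxymethoxy)-6-(2-methylbut-3-en-2-yl)chromane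
Conditions: Pd(OAc)2 (5 mol %), rac-2-(di-tert-butylphosphino)-1,1′-binaphthyl (6 mol %), Cs2CO3 (1.5 equiv), toluene, 70 °C
Reagents that add atoms: none
Why: Zerovalent palladium formed in situ inserts into the C8a–Br bond, the carbonate deprotonates the palladium-bound C2 alcohol, and C–O reductive elimination from the seven-membered aryl(alkoxo)palladacycle releases the chroman; the closest known reaction is the Buchwald-type intramolecular etherification of aryl bromides with secondary alcohols. Ring C closes as a six-membered ring by intramolecular O-arylation, an exo closure in which the C8a–Br bond being replaced lies outside the new ring. No stereocentre is created, because the C2–O bond is never broken and the (S) configuration from step 13 is carried over with retention. The selectivity needed is C–O reductive elimination over β-hydride elimination of the secondary benzylic alkoxide, which the bulky electron-rich di-tert-butylphosphine and the favourable six-ring geometry should secure. The vinyl group para to the bromide cannot reach the palladium centre within the molecule and the trisubstituted prenyl alkenes resist carbopalladation, so Heck pathways should stay in the background.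

Step 15
Reactants: 20 the tris-MOM chroman
Product: 21 Kazinol E, (S)-2-[4,5-dihydroxy-2,3-bis(3-methylbut-2-en-1-yl)phenyl]-6-(2-methylbut-3-en-2-yl)chroman-7-ol
Conditions: HCl (about 1 M) in MeOH/THF, rt to 40 °C, under argon
Reagents that add atoms: none
Why: Acid-catalysed acetal methanolysis should cleave the three aryl MOM ethers well below the acidity and temperature needed for cyclisation of a prenyl or 1,1-dimethylallyl group onto a neighbouring phenol, and it does not affect C2.

**Compound list**

1 | 2-bromo-4-hydroxybenzonitrile | N#Cc1ccc(O)cc1Br | starting material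
2 | 2-bromo-4-hydroxy-5-iodobenzonitrile | N#Cc1cc(I)c(O)cc1Br | intermediate
3 | 2-bromo-5-iodo-4-(methoxymethoxy)benzonitrile | N#Cc1cc(I)c(OCOC)cc1Br | intermediate
4 | 4,4,5,5-tetramethyl-2-(3-methylbut-2-en-1-yl)-1,3,2-dioxaborolane (prenylB(pin)) | CC(C)=CCB1OC(C)(C)C(C)(C)O1 | starting material
5 | 2-bromo-4-(methoxymethoxy)-5-(2-methylbut-3-en-2-yl)benzonitrile | N#Cc1cc(C(C)(C)C=C)c(OCOC)cc1Br | intermediate
6 | N-(diisobutylaluminio)aldimine of aldehyde 7 (not isolated) | CC(C)C[Al](CC(C)C)N=Cc1cc(C(C)(C)C=C)c(OCOC)cc1Br | intermediate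
7 | 2-bromo-4-(methoxymethoxy)-5-(2-methylbut-3-en-2-yl)benzaldehyde | O=Cc1cc(C(C)(C)C=C)c(OCOC)cc1Br | intermediate
8 | 3-bromo-4-hydroxy-5-methoxybenzaldehyde (5-bromovanillin) | O=Cc1cc(OC)c(O)c(Br)c1 | starting material
9 | 2,3-dibromo-4-hydroxy-5-methoxybenzaldehyde | O=Cc1cc(OC)c(O)c(Br)c1Br | intermediate
10 | 2,3-dibromo-4,5-dihydroxybenzaldehyde | O=Cc1cc(O)c(O)c(Br)c1Br | intermediate
11 | 2,3-dibromo-4,5-bis(methoxymethoxy)benzaldehyde | O=Cc1cc(OCOC)c(OCOC)c(Br)c1Br | intermediate
12 | rac-1-[2,3-dibromo-4,5-bis(methoxymethoxy)phenyl]ethan-1-ol | CC(O)c1cc(OCOC)c(OCOC)c(Br)c1Br | intermediate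
13 | 1-[2,3-dibromo-4,5-bis(methoxymethoxy)phenyl]ethan-1-one | CC(=O)c1cc(OCOC)c(OCOC)c(Br)c1Br | intermediate
14 | 1-[3-bromo-4,5-bis(methoxymethoxy)-2-(3-methylbut-2-en-1-yl)phenyl]ethan-1-one (not isolated) | CC(=O)c1cc(OCOC)c(OCOC)c(Br)c1CC=C(C)C | intermediate
15 | 1-[4,5-bis(methoxymethoxy)-2,3-bis(3-methylbut-2-en-1-yl)phenyl]ethan-1-one | CC(=O)c1cc(OCOC)c(OCOC)c(CC=C(C)C)c1CC=C(C)C | intermediate
16 | rac-3-[2-bromo-4-(methoxymethoxy)-5-(2-methylbut-3-en-2-yl)phenyl]-3-hydroxy-1-[4,5-bis(methoxymethoxy)-2,3-bis(3-methylbut-2-en-1-yl)phenyl]propan-1-one (not isolated) | O=C(CC(O)c1cc(C(C)(C)C=C)c(OCOC)cc1Br)c1cc(OCOC)c(OCOC)c(CC=C(C)C)c1CC=C(C)C | intermediate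
17 | (E)-3-[2-bromo-4-(methoxymethoxy)-5-(2-methylbut-3-en-2-yl)phenyl]-1-[4,5-bis(methoxymethoxy)-2,3-bis(3-methylbut-2-en-1-yl)phenyl]prop-2-en-1-one | O=C(/C=C/c1cc(C(C)(C)C=C)c(OCOC)cc1Br)c1cc(OCOC)c(OCOC)c(CC=C(C)C)c1CC=C(C)C | intermediate
18 | 3-[2-bromo-4-(methoxymethoxy)-5-(2-methylbut-3-en-2-yl)phenyl]-1-[4,5-bis(methoxymethoxy)-2,3-bis(3-methylbut-2-en-1-yl)phenyl]propan-1-one | O=C(CCc1cc(C(C)(C)C=C)c(OCOC)cc1Br)c1cc(OCOC)c(OCOC)c(CC=C(C)C)c1CC=C(C)C | intermediate
19 | (S)-1-[4,5-bis(methoxymethoxy)-2,3-bis(3-methylbut-2-en-1-yl)phenyl]-3-[2-bromo-4-(methoxymethoxy)-5-(2-methylbut-3-en-2-yl)phenyl]propan-1-ol | O[C@H](c1cc(OCOC)c(OCOC)c(CC=C(C)C)c1CC=C(C)C)CCc1cc(C(C)(C)C=C)c(OCOC)cc1Br | intermediate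
20 | (S)-2-[4,5-bis(methoxymethoxy)-2,3-bis(3-methylbut-2-en-1-yl)phenyl]-7-(methoxymethoxy)-6-(2-methylbut-3-en-2-yl)chromane | C=CC(C)(C)c1cc2c(cc1OCOC)O[C@H](c1cc(OCOC)c(OCOC)c(CC=C(C)C)c1CC=C(C)C)CC2 | intermediate
21 | Kazinol E, (S)-2-[4,5-dihydroxy-2,3-bis(3-methylbut-2-en-1-yl)phenyl]-6-(2-methylbut-3-en-2-yl)chroman-7-ol | C=CC(C)(C)c1cc2c(cc1O)O[C@H](c1cc(O)c(O)c(CC=C(C)C)c1CC=C(C)C)CC2 | target

**Step count and risks**

Total: 15 steps. Longest linear sequence: 11 steps (steps 5–10, then 11–15, from 5-bromovanillin 8).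

Step 3 (γ-selective prenylation). The ortho MOM ether crowds the palladium, so the tertiary σ-allyl intermediate may isomerise to the primary one before reductive elimination and give the linear prenyl isomer; late in the reaction the catalyst may also insert into the C–Br bond ortho to the nitrile. The fallback sets out from phenol 1 and uses a sigmatropic route. O-alkylation with 1-bromo-3-methylbut-2-ene (K2CO3, acetone) would give 2-bromo-4-[(3-methylbut-2-en-1-yl)oxy]benzonitrile F1. Heating in N,N-diethylaniline at about 190 °C would bring about the aromatic Claisen rearrangement, in which the [3,3] shift inverts the allyl unit by necessity and the ortho site next to bromine is the more hindered, to give 2-bromo-4-hydroxy-5-(2-methylbut-3-en-2-yl)benzonitrile F2. MOM protection as in step 2 comes back to the route at 5.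

Step 10 (double α-selective prenylation). The second coupling at the bromide flanked by a prenyl group and a MOM ether may stall or end in protodebromination, and leakage through the tertiary σ-allyl palladium would give reverse-prenyl isomers. The fallback sets out from dibromide 13 and separates C–C coupling from the regiochemical question. Double Stille allylation with allyltributylstannane (Pd(PPh3)4, toluene, 110 °C) would give 1-[4,5-bis(methoxymethoxy)-2,3-di(prop-2-en-1-yl)phenyl]ethan-1-one F3, for which α and γ attack are identical. Double olefin cross-metathesis with excess 2-methylbut-2-ene (second-generation Grubbs catalyst RuCl2(=CHPh)(PCy3)(H2IMes), CH2Cl2, 40 °C) comes back to the route at 15.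

Step 14 (key C–O coupling). β-Hydride elimination from the palladium alkoxide may outrun C–O reductive elimination on this electron-rich aryl palladium, returning ketone 18 and a debrominated arene. The fallback sets out from bromo alcohol 19 and forms the same O1–C8a bond with copper, whose alkoxides do not follow that path. Aromatic halogen exchange (CuI, NaI, trans-N,N′-dimethylcyclohexane-1,2-diamine, dioxane, 110 °C) would give (S)-1-[4,5-bis(methoxymethoxy)-2,3-bis(3-methylbut-2-en-1-yl)phenyl]-3-[2-iodo-4-(methoxymethoxy)-5-(2-methylbut-3-en-2-yl)phenyl]propan-1-ol F4. Ullmann-type intramolecular O-arylation (CuI, 1,10-phenanthroline, Cs2CO3, toluene, 110 °C) comes back to the route at 20, again without touching the C2–O bond.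

**Further compounds**

F1 | step 3 | 2-bromo-4-[(3-methylbut-2-en-1-yl)oxy]benzonitrile | N#Cc1ccc(OCC=C(C)C)cc1Br
F2 | step 3 | 2-bromo-4-hydroxy-5-(2-methylbut-3-en-2-yl)benzonitrile | N#Cc1cc(C(C)(C)C=C)c(O)cc1Br
F3 | step 10 | 1-[4,5-bis(methoxymethoxy)-2,3-di(prop-2-en-1-yl)phenyl]ethan-1-one | CC(=O)c1cc(OCOC)c(OCOC)c(CC=C)c1CC=C
F4 | step 14 | (S)-1-[4,5-bis(methoxymethoxy)-2,3-bis(3-methylbut-2-en-1-yl)phenyl]-3-[2-iodo-4-(methoxymethoxy)-5-(2-methylbut-3-en-2-yl)phenyl]propan-1-ol | O[C@H](c1cc(OCOC)c(OCOC)c(CC=C(C)C)c1CC=C(C)C)CCc1cc(C(C)(C)C=C)c(OCOC)cc1I
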